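**Retrosynthetic overview**
1. The last C–C bond, C1a–C13b, comes from a nickel-catalysed reductive conjugate allylation. Unit b is an 11(13)-methylene lactone; unit a is a C1 allylic ester whose own methylene is masked as a Mannich base. Both partners come from one macrocyclic lactone.
2. The ten-membered ring is closed by an intramolecular B-alkyl Suzuki coupling (C3–C4) between a terminal vinyl group and a (Z)-vinyl iodide.
3. The γ-lactone and C8 come from Felkin addition of a (Z)-alkenylmagnesium (C9) to a C8 aldehyde, then lactonisation onto C12.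
4. The western aldehyde (C6, C7) comes from a thiazolidinethione syn-aldol of a succinate half ester with (Z)-3-iodobut-2-enal. The eastern iodide (C1, C9=C10) comes from a lipase-resolved enynol by anti-carbomagnesiation and iodination.
5. Ring order in each unit: γ-lactone first, then the ten-membered carbocycle; the two bicyclic units are joined at the end.

Convention (one line): each C15 unit is numbered as a germacranolide (ring C1–C10, methyl C14 on C10, methyl C15 on C4, lactone carbons C11–C13, lactone oxygen on C8); suffix a = unit that ends with the 11(13)-methylene, suffix b = the 11,13-dihydro unit; the inter-unit bond is C1a–C13b.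

**Route**

Step 1
Reactants: 1 but-2-yn-1-ol
Product: 3 (2Z)-3-iodobut-2-en-1-ol, via cyclic vinylalanate 2 (not isolated)
Conditions: NaAlH2(OCH2CH2OMe)2, Et2O, 0 °C to rt; EtOAc; then I2, THF, −78 °C to 0 °C
Reagents that add atoms: iodine II
Why: Hydroxyl-directed trans-hydroalumination of the propargylic alcohol places aluminium on C3 in a five-membered alanate, and iodinolysis with retention gives the (Z)-vinyl iodide (hydroalumination–iodination).

Step 2
Reactants: 3 (2Z)-3-iodobut-2-en-1-ol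
Product: 4 (2Z)-3-iodobut-2-enal
Conditions: MnO2, CH2Cl2, rt
Reagents that add atoms: none
Why: Allylic alcohol oxidation with MnO2 is mild and leaves the vinyl iodide and the Z geometry untouched.

Step 3
Reactants: 5 succinic anhydride
Product: 6 4-tert-butoxy-4-oxobutanoic acid
Conditions: t-BuOH, N-hydroxysuccinimide (cat.), DMAP (cat.), Et3N, toluene, reflux
Reagents that add atoms: tert-butanol CC(C)(C)O
Why: Nucleophile-catalysed alcoholysis of the cyclic anhydride gives the half ester, and the tert-butyl ester later resists both lactonisation at C6–O and hydride reduction.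

Step 4
Reactants: 6 4-tert-butoxy-4-oxobutanoic acid
Product: 7 tert-butyl 4-[(4S)-4-benzyl-2-thioxo-1,3-thiazolidin-3-yl]-4-oxobutanoate
Conditions: (4S)-4-benzyl-1,3-thiazolidine-2-thione, EDC·HCl, DMAP, CH2Cl2, 0 °C to rt
Reagents that add atoms: (4S)-4-benzyl-1,3-thiazolidine-2-thione S=C1N[C@@H](Cc2ccccc2)CS1
Why: Carbodiimide (Steglich-type) N-acylation gives the activated thioimide needed for the auxiliary-controlled aldol.

Step 5
Reactants: 7 tert-butyl 4-[(4S)-4-benzyl-2-thioxo-1,3-thiazolidin-3-yl]-4-oxobutanoate; 4 (2Z)-3-iodobut-2-enal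
Product: 9 tert-butyl (3S,4S,5Z)-3-{[(4S)-4-benzyl-2-thioxo-1,3-thiazolidin-3-yl]carbonyl}-4-hydroxy-6-iodohept-5-enoate, via chlorotitanium (Z)-enolate 8 (not isolated)
Conditions: TiCl4, i-Pr2NEt, N-methyl-2-pyrrolidinone, CH2Cl2, 0 °C; then 4, −78 °C to 0 °C
Reagents that add atoms: none
Why: The Crimmins titanium aldol of the (Z)-enolate runs through the non-chelated Zimmerman–Traxler chair ("Evans syn"), with the (4S)-benzyl group shielding one enolate face, so C6 and C7 (C4 and C3 of the heptenoate) are set together as 6,7-syn.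

Step 6
Reactants: 9 tert-butyl (3S,4S,5Z)-3-{[(4S)-4-benzyl-2-thioxo-1,3-thiazolidin-3-yl]carbonyl}-4-hydroxy-6-iodohept-5-enoate
Product: 10 tert-butyl (3S,4S,5Z)-3-{[(4S)-4-benzyl-2-thioxo-1,3-thiazolidin-3-yl]carbonyl}-6-iodo-4-[(triisopropylsilyl)oxy]hept-5-enoate
Conditions: TIPSOTf, 2,6-lutidine, CH2Cl2, 0 °C
Reagents that add atoms: triisopropylsilyl trifluoromethanesulfonate CC(C)[Si](OS(=O)(=O)C(F)(F)F)(C(C)C)C(C)C
Why: Silyl triflate silylation blocks C6–O (which must never lactonise onto C12) with a group that resists 1,3-migration and prevents retro-aldol.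

Step 7
Reactants: 10 tert-butyl (3S,4S,5Z)-3-{[(4S)-4-benzyl-2-thioxo-1,3-thiazolidin-3-yl]carbonyl}-6-iodo-4-[(triisopropylsilyl)oxy]hept-5-enoate
Product: 11 tert-butyl (3S,4S,5Z)-3-formyl-6-iodo-4-[(triisopropylsilyl)oxy]hept-5-enoate
Conditions: i-Bu2AlH, CH2Cl2, −78 °C; aq potassium sodium tartrate
Reagents that add atoms: none
Why: The thioimide is far more electrophilic than the tert-butyl ester, so hydride reduction at −78 °C stops at the aluminium hemiaminal, which collapses to the C8 aldehyde on work-up (reductive auxiliary cleavage).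

Step 8
Reactants: 12 prop-2-enal; 13 ethynyltrimethylsilane
Product: 15 rac-5-(trimethylsilyl)pent-1-en-4-yn-3-ol, via lithium silylacetylide 14 (not isolated)
Conditions: n-BuLi, THF, −78 °C; then 12, −78 °C
Reagents that add atoms: none
Why: 1,2-Addition of the lithium acetylide to the enal (acetylide addition) is fast at −78 °C and joins C1–C3 to C9–C10.

Step 9
Reactants: 15 rac-5-(trimethylsilyl)pent-1-en-4-yn-3-ol
Product: 16 (3S)-5-(trimethylsilyl)pent-1-en-4-yn-3-ol
Conditions: Amano lipase PS, vinyl acetate, hexane, 30 °C, stopped at about 52% conversion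
Reagents that add atoms: none
Why: Lipase-catalysed kinetic resolution (transesterification) acylates the (R)-alcohol by the Kazlauskas rule (silylalkynyl as the large group) and leaves the (S)-alcohol, which becomes C1.

Step 10
Reactants: 16 (3S)-5-(trimethylsilyl)pent-1-en-4-yn-3-ol
Product: 17 (3S)-pent-1-en-4-yn-3-ol
Conditions: K2CO3, MeOH, rt
Reagents that add atoms: none
Why: Base-catalysed methanolysis of the alkynyl C–Si bond (protodesilylation) frees the terminal alkyne without touching the carbinol centre.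

Step 11
Reactants: 17 (3S)-pent-1-en-4-yn-3-ol
Product: 19 (1Z,3S)-1-iodo-2-methylpenta-1,4-dien-3-ol, via cyclic alkenylmagnesium alkoxide 18 (not isolated)
Conditions: MeMgBr (3 equiv), CuI (20 mol %), THF/Et2O, −10 °C to rt; then I2, −78 °C to 0 °C
Reagents that add atoms: methylmagnesium bromide C[Mg]Br; iodine II
Why: Copper-catalysed anti-carbomagnesiation of the propargylic alkoxide delivers methyl to the proximal alkyne carbon and forms a five-membered magnesium chelate, whose iodinolysis with retention gives the (Z)-iodide carrying the C10 methyl.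

Step 12
Reactants: 19 (1Z,3S)-1-iodo-2-methylpenta-1,4-dien-3-ol
Product: 20 tert-butyl{[(1Z,3S)-1-iodo-2-methylpenta-1,4-dien-3-yl]oxy}dimethylsilane
Conditions: TBSCl, imidazole, DMF, rt
Reagents that add atoms: tert-butyldimethylsilyl chloride CC(C)(C)[Si](C)(C)Cl
Why: Imidazole-mediated silylation protects C1–O with a group that can later be removed selectively next to the TIPS ether.

Step 13
Reactants: 20 tert-butyl{[(1Z,3S)-1-iodo-2-methylpenta-1,4-dien-3-yl]oxy}dimethylsilane; 11 tert-butyl (3S,4S,5Z)-3-formyl-6-iodo-4-[(triisopropylsilyl)oxy]hept-5-enoate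
Product: 22 tert-butyl (3R,4S,5Z,7S)-7-[(tert-butyldimethylsilyl)oxy]-4-hydroxy-3-{(1S,2Z)-3-iodo-1-[(triisopropylsilyl)oxy]but-2-en-1-yl}-6-methylnona-5,8-dienoate, via alkenylmagnesium chloride 21 (not isolated)
Conditions: i-PrMgCl·LiCl, THF, 0 °C to rt; then 11, THF/CH2Cl2, −78 °C to −40 °C
Reagents that add atoms: none
Why: Iodine–magnesium exchange keeps the alkene geometry, and the alkenylmagnesium adds to the α-branched aldehyde under Felkin–Anh control (C6 branch anti, attack past H), placing C8–O syn to the C7 acetate arm (8S) as the trans-lactone requires; the minor 8-epimer is removed here.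

Step 14
Reactants: 22 tert-butyl (3R,4S,5Z,7S)-7-[(tert-butyldimethylsilyl)oxy]-4-hydroxy-3-{(1S,2Z)-3-iodo-1-[(triisopropylsilyl)oxy]but-2-en-1-yl}-6-methylnona-5,8-dienoate
Product: 23 (4R,5S)-5-{(1Z,3S)-3-[(tert-butyldimethylsilyl)oxy]-2-methylpenta-1,4-dien-1-yl}-4-{(1S,2Z)-3-iodo-1-[(triisopropylsilyl)oxy]but-2-en-1-yl}oxolan-2-one
Conditions: KOt-Bu (10 mol %), THF, 0 °C
Reagents that add atoms: none
Why: Alkoxide-catalysed intramolecular transesterification (lactonisation) closes the five-membered 12,8-lactone, the expelled tert-butoxide carries the chain, and only C8–O is free to cyclise.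

Step 15
Reactants: 23 (4R,5S)-5-{(1Z,3S)-3-[(tert-butyldimethylsilyl)oxy]-2-methylpenta-1,4-dien-1-yl}-4-{(1S,2Z)-3-iodo-1-[(triisopropylsilyl)oxy]but-2-en-1-yl}oxolan-2-one
Product: 25 (1S,4Z,6R,7R,8S,9Z)-1-[(tert-butyldimethylsilyl)oxy]-6-[(triisopropylsilyl)oxy]-13-norgermacra-4,9-dien-12,8-olide, via B-alkyl-9-BBN adduct 24 (not isolated)
Conditions: 9-BBN-H, THF, rt; then slow addition to Pd(dppf)Cl2 (20 mol %), AsPh3, Cs2CO3, DMF/THF/H2O, 50 °C, 2 mM; mildly acidic work-up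
Reagents that add atoms: none
Why: 9-BBN hydroborates only the terminal vinyl group, and the intramolecular B-alkyl Suzuki–Miyaura coupling with the (Z)-vinyl iodide under high dilution closes the ten-membered ring with retention of the C4=C5 geometry, helped by the low strain of a (Z,Z)-cyclodeca-1,6-diene and the turn imposed by the trans-lactone.

Step 16
Reactants: 25 (1S,4Z,6R,7R,8S,9Z)-1-[(tert-butyldimethylsilyl)oxy]-6-[(triisopropylsilyl)oxy]-13-norgermacra-4,9-dien-12,8-olide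
Product: 27 (1S,4Z,6R,7R,8S,9Z,11S)-1-[(tert-butyldimethylsilyl)oxy]-13-(dimethylamino)-6-[(triisopropylsilyl)oxy]germacra-4,9-dien-12,8-olide, via lithium enolate 26 (not isolated)
Conditions: LiN(i-Pr)2, THF, −78 °C; then [Me2N=CH2]I, −78 °C to rt
Reagents that add atoms: N,N-dimethylmethyleneiminium iodide C=[N+](C)C.[I-]
Why: Kinetic lactone enolate formation and Mannich alkylation with Eschenmoser's salt install C13 anti to the C6 branch as a dimethylaminomethyl group, which is the masked methylene of unit a and the methylene precursor of unit b.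

Step 17
Reactants: 27 (1S,4Z,6R,7R,8S,9Z,11S)-1-[(tert-butyldimethylsilyl)oxy]-13-(dimethylamino)-6-[(triisopropylsilyl)oxy]germacra-4,9-dien-12,8-olide
Product: 29 (1S,4Z,6R,7R,8S,9Z)-1-[(tert-butyldimethylsilyl)oxy]-6-[(triisopropylsilyl)oxy]germacra-4,9,11(13)-trien-12,8-olide, via trimethylammonium iodide 28 (not isolated)
Conditions: MeI, MeOH, rt; then aq NaHCO3, CH2Cl2, rt
Reagents that add atoms: none
Why: N-Methylation followed by mild base-induced Hofmann-type β-elimination of trimethylamine unveils the 11(13)-methylene lactone, the Michael acceptor that becomes unit b.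

Step 18
Reactants: 27 (1S,4Z,6R,7R,8S,9Z,11S)-1-[(tert-butyldimethylsilyl)oxy]-13-(dimethylamino)-6-[(triisopropylsilyl)oxy]germacra-4,9-dien-12,8-olide
Product: 30 (1S,4Z,6R,7R,8S,9Z,11S)-13-(dimethylamino)-1-hydroxy-6-[(triisopropylsilyl)oxy]germacra-4,9-dien-12,8-olide
Conditions: HF·pyridine, pyridine, THF, 0 °C
Reagents that add atoms: none
Why: Buffered fluoride cleaves the secondary TBS ether much faster than the TIPS ether (selective desilylation), freeing only C1–OH.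

Step 19
Reactants: 30 (1S,4Z,6R,7R,8S,9Z,11S)-13-(dimethylamino)-1-hydroxy-6-[(triisopropylsilyl)oxy]germacra-4,9-dien-12,8-olide
Product: 31 (1R,4Z,6R,7R,8S,9Z,11S)-13-(dimethylamino)-6-[(triisopropylsilyl)oxy]germacra-4,9-dien-12,8-olid-1-yl 3,5-bis(trifluoromethyl)benzoate
Conditions: 3,5-bis(trifluoromethyl)benzoic acid, PPh3, DIAD, toluene, 0 °C to rt
Reagents that add atoms: 3,5-bis(trifluoromethyl)benzoic acid OC(=O)c1cc(cc(c1)C(F)(F)F)C(F)(F)F
Why: Mitsunobu esterification inverts C1 by SN2 displacement of the oxyphosphonium ion and installs an electron-poor benzoate that ionises more readily than the allylic lactone C8–O bonds.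

Step 20
Reactants: 31 (1R,4Z,6R,7R,8S,9Z,11S)-13-(dimethylamino)-6-[(triisopropylsilyl)oxy]germacra-4,9-dien-12,8-olid-1-yl 3,5-bis(trifluoromethyl)benzoate; 29 (1S,4Z,6R,7R,8S,9Z)-1-[(tert-butyldimethylsilyl)oxy]-6-[(triisopropylsilyl)oxy]germacra-4,9,11(13)-trien-12,8-olide
Product: 33 protected dimer in which C1a of the (1R,4Z,6R,7R,8S,9Z,11S)-13-(dimethylamino)-6-[(triisopropylsilyl)oxy]germacra-4,9-dien-12,8-olide unit a is bonded to C13b of the (1S,4Z,6R,7R,8S,9Z,11R)-1-[(tert-butyldimethylsilyl)oxy]-6-[(triisopropylsilyl)oxy]germacra-4,9-dien-12,8-olide unit b, via 11b-epimer 32 (not isolated)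
Conditions: NiBr2(dme) (10 mol %), 4,4'-di-tert-butyl-2,2'-bipyridine (12 mol %), Mn powder (3 equiv), H2O (3 equiv), 29 (1.5 equiv), N,N-dimethylacetamide, 0 °C to rt; then DBU (0.3 equiv), CH2Cl2, rt
Reagents that add atoms: none
Why: Proposed new method: a nickel-catalysed, stereoinvertive reductive conjugate allylation (formal hydroallylation of an α-methylene lactone by a secondary allylic ester) in which zerovalent nickel ionises the C1a ester anti to the leaving group, the η3-allylnickel transfers its less hindered terminus (C1a, remote from the oxygenated C8a) on the nickel-bearing face to the terminal carbon C13b of the coordinated methylene lactone, Mn turns over the resulting nickel enolate and water protonates it, so that C1a is made with net inversion (the new bond takes the place of the original 1S oxygen) and DBU then equilibrates C11b to the more stable trans (11R) lactone; the closest known reactions are the nickel-catalysed reductive conjugate addition of organic halides to enones and the nickel-catalysed reductive allyl–alkyl cross-electrophile coupling.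

Step 21
Reactants: 33 protected dimer (unit a Mannich base, C1a–C13b bond, silyl ethers at O6a, O6b and O1b)
Product: 35 1b-O-tert-butyldimethylsilyl-6a,6b-bis-O-triisopropylsilyl ether of the target, via trimethylammonium iodide 34 (not isolated)
Conditions: MeI, MeOH/THF, rt; then aq NaHCO3, CH2Cl2, rt
Reagents that add atoms: none
Why: Quaternisation and Hofmann-type β-elimination restore the 11(13)-methylene lactone of unit a, while the dihydro lactone of unit b has no β-leaving group and is unchanged.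

Step 22
Reactants: 35 1b-O-tert-butyldimethylsilyl-6a,6b-bis-O-triisopropylsilyl ether of the target
Product: 36 target, (1R,4Z,6R,7S,8S,9Z)-6-hydroxygermacra-4,9,11(13)-trien-12,8-olide (unit a) bonded at C1a to C13b of (1S,4Z,6R,7S,8S,9Z,11R)-1,6-dihydroxygermacra-4,9-dien-12,8-olide (unit b)
Conditions: HF·pyridine, pyridine, THF, 0 °C to rt
Reagents that add atoms: none
Why: Buffered fluoride-mediated global desilylation frees the three hydroxyls under near-neutral conditions, avoiding conjugate addition to the methylene lactone and translactonisation to O6.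

**Compound list**
1 | but-2-yn-1-ol | CC#CCO | starting material
2 | sodium 2,2-bis(2-methoxyethoxy)-3-methyl-2,5-dihydro-1,2-oxaluminol-2-uide (cyclic vinylalanate) | CC1=CCO[Al-]1(OCCOC)OCCOC.[Na+] | intermediate
3 | (2Z)-3-iodobut-2-en-1-ol | C/C(I)=C/CO | intermediate
4 | (2Z)-3-iodobut-2-enal | C/C(I)=C/C=O | intermediate
5 | succinic anhydride (oxolane-2,5-dione) | O=C1CCC(=O)O1 | starting material
6 | 4-tert-butoxy-4-oxobutanoic acid | CC(C)(C)OC(=O)CCC(=O)O | intermediate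
7 | tert-butyl 4-[(4S)-4-benzyl-2-thioxo-1,3-thiazolidin-3-yl]-4-oxobutanoate | CC(C)(C)OC(=O)CCC(=O)N1[C@@H](Cc2ccccc2)CSC1=S | intermediate
8 | trichlorotitanium (Z)-enolate of 7 | CC(C)(C)OC(=O)C/C=C(\O[Ti](Cl)(Cl)Cl)N1[C@@H](Cc2ccccc2)CSC1=S | intermediate
9 | tert-butyl (3S,4S,5Z)-3-{[(4S)-4-benzyl-2-thioxo-1,3-thiazolidin-3-yl]carbonyl}-4-hydroxy-6-iodohept-5-enoate | CC(C)(C)OC(=O)C[C@H](C(=O)N1[C@@H](Cc2ccccc2)CSC1=S)[C@H](O)/C=C(/C)I | intermediate
10 | tert-butyl (3S,4S,5Z)-3-{[(4S)-4-benzyl-2-thioxo-1,3-thiazolidin-3-yl]carbonyl}-6-iodo-4-[(triisopropylsilyl)oxy]hept-5-enoate | CC(C)(C)OC(=O)C[C@H](C(=O)N1[C@@H](Cc2ccccc2)CSC1=S)[C@H](O[Si](C(C)C)(C(C)C)C(C)C)/C=C(/C)I | intermediate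
11 | tert-butyl (3S,4S,5Z)-3-formyl-6-iodo-4-[(triisopropylsilyl)oxy]hept-5-enoate | CC(C)(C)OC(=O)C[C@H](C=O)[C@H](O[Si](C(C)C)(C(C)C)C(C)C)/C=C(/C)I | intermediate
12 | prop-2-enal (acrolein) | C=CC=O | starting material
13 | ethynyltrimethylsilane | C#C[Si](C)(C)C | starting material
14 | lithium (trimethylsilyl)acetylide | [Li]C#C[Si](C)(C)C | intermediate
15 | rac-5-(trimethylsilyl)pent-1-en-4-yn-3-ol | C=CC(O)C#C[Si](C)(C)C | intermediate
16 | (3S)-5-(trimethylsilyl)pent-1-en-4-yn-3-ol | C=C[C@H](O)C#C[Si](C)(C)C | intermediate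
17 | (3S)-pent-1-en-4-yn-3-ol | C=C[C@H](O)C#C | intermediate
18 | (5S)-5-ethenyl-4-methyl-2,5-dihydro-1,2-oxamagnesole (cyclic alkenylmagnesium alkoxide) | C=C[C@@H]1O[Mg]C=C1C | intermediate
19 | (1Z,3S)-1-iodo-2-methylpenta-1,4-dien-3-ol | C=C[C@H](O)/C(C)=C\I | intermediate
20 | tert-butyl{[(1Z,3S)-1-iodo-2-methylpenta-1,4-dien-3-yl]oxy}dimethylsilane | C=C[C@H](O[Si](C)(C)C(C)(C)C)/C(C)=C\I | intermediate
21 | {(1Z,3S)-3-[(tert-butyldimethylsilyl)oxy]-2-methylpenta-1,4-dien-1-yl}magnesium chloride | C=C[C@H](O[Si](C)(C)C(C)(C)C)/C(C)=C\[Mg]Cl | intermediate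
22 | tert-butyl (3R,4S,5Z,7S)-7-[(tert-butyldimethylsilyl)oxy]-4-hydroxy-3-{(1S,2Z)-3-iodo-1-[(triisopropylsilyl)oxy]but-2-en-1-yl}-6-methylnona-5,8-dienoate | CC(C)(C)OC(=O)C[C@H]([C@@H](O)/C=C(/C)[C@@H](O[Si](C)(C)C(C)(C)C)C=C)[C@H](O[Si](C(C)C)(C(C)C)C(C)C)/C=C(/C)I | intermediate
23 | (4R,5S)-5-{(1Z,3S)-3-[(tert-butyldimethylsilyl)oxy]-2-methylpenta-1,4-dien-1-yl}-4-{(1S,2Z)-3-iodo-1-[(triisopropylsilyl)oxy]but-2-en-1-yl}oxolan-2-one | O=C1C[C@@H]([C@H](O[Si](C(C)C)(C(C)C)C(C)C)/C=C(/C)I)[C@H](/C=C(/C)[C@@H](O[Si](C)(C)C(C)(C)C)C=C)O1 | intermediate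
24 | B-alkyl-9-borabicyclo[3.3.1]nonane adduct of 23 (boron on C3) | O=C1C[C@@H]([C@H](O[Si](C(C)C)(C(C)C)C(C)C)/C=C(/C)I)[C@H](/C=C(/C)[C@@H](O[Si](C)(C)C(C)(C)C)CCB2C3CCCC2CCC3)O1 | intermediate
25 | (1S,4Z,6R,7R,8S,9Z)-1-[(tert-butyldimethylsilyl)oxy]-6-[(triisopropylsilyl)oxy]-13-norgermacra-4,9-dien-12,8-olide | C1C(=O)O[C@H]2/C=C(/C)[C@@H](O[Si](C)(C)C(C)(C)C)CC/C(C)=C\[C@@H](O[Si](C(C)C)(C(C)C)C(C)C)[C@H]12 | intermediate
26 | lithium enolate of 25 | C1=C(O[Li])O[C@H]2/C=C(/C)[C@@H](O[Si](C)(C)C(C)(C)C)CC/C(C)=C\[C@@H](O[Si](C(C)C)(C(C)C)C(C)C)[C@H]12 | intermediate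
27 | (1S,4Z,6R,7R,8S,9Z,11S)-1-[(tert-butyldimethylsilyl)oxy]-13-(dimethylamino)-6-[(triisopropylsilyl)oxy]germacra-4,9-dien-12,8-olide | CN(C)C[C@H]1C(=O)O[C@H]2/C=C(/C)[C@@H](O[Si](C)(C)C(C)(C)C)CC/C(C)=C\[C@@H](O[Si](C(C)C)(C(C)C)C(C)C)[C@@H]21 | intermediate
28 | N-methyl trimethylammonium iodide of 27 | C[N+](C)(C)C[C@H]1C(=O)O[C@H]2/C=C(/C)[C@@H](O[Si](C)(C)C(C)(C)C)CC/C(C)=C\[C@@H](O[Si](C(C)C)(C(C)C)C(C)C)[C@@H]21.[I-] | intermediate
29 | (1S,4Z,6R,7R,8S,9Z)-1-[(tert-butyldimethylsilyl)oxy]-6-[(triisopropylsilyl)oxy]germacra-4,9,11(13)-trien-12,8-olide | C=C1C(=O)O[C@H]2/C=C(/C)[C@@H](O[Si](C)(C)C(C)(C)C)CC/C(C)=C\[C@@H](O[Si](C(C)C)(C(C)C)C(C)C)[C@H]12 | intermediate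
30 | (1S,4Z,6R,7R,8S,9Z,11S)-13-(dimethylamino)-1-hydroxy-6-[(triisopropylsilyl)oxy]germacra-4,9-dien-12,8-olide | CN(C)C[C@H]1C(=O)O[C@H]2/C=C(/C)[C@@H](O)CC/C(C)=C\[C@@H](O[Si](C(C)C)(C(C)C)C(C)C)[C@@H]21 | intermediate
31 | (1R,4Z,6R,7R,8S,9Z,11S)-13-(dimethylamino)-6-[(triisopropylsilyl)oxy]germacra-4,9-dien-12,8-olid-1-yl 3,5-bis(trifluoromethyl)benzoate | CN(C)C[C@H]1C(=O)O[C@H]2/C=C(/C)[C@H](OC(=O)c3cc(cc(c3)C(F)(F)F)C(F)(F)F)CC/C(C)=C\[C@@H](O[Si](C(C)C)(C(C)C)C(C)C)[C@@H]21 | intermediate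
32 | 11b-epimer (11bS) of 33 | CN(C)C[C@H]1C(=O)O[C@H]2/C=C(/C)[C@@H](C[C@@H]3C(=O)O[C@H]4/C=C(/C)[C@@H](O[Si](C)(C)C(C)(C)C)CC/C(C)=C\[C@@H](O[Si](C(C)C)(C(C)C)C(C)C)[C@@H]43)CC/C(C)=C\[C@@H](O[Si](C(C)C)(C(C)C)C(C)C)[C@H]12 | intermediate
33 | protected dimer: unit a (1R,4Z,6R,7R,8S,9Z,11S)-13-(dimethylamino)-6-[(triisopropylsilyl)oxy]germacra-4,9-dien-12,8-olide bonded at C1a to C13b of unit b (1S,4Z,6R,7R,8S,9Z,11R)-1-[(tert-butyldimethylsilyl)oxy]-6-[(triisopropylsilyl)oxy]germacra-4,9-dien-12,8-olide | CN(C)C[C@H]1C(=O)O[C@H]2/C=C(/C)[C@@H](C[C@H]3C(=O)O[C@H]4/C=C(/C)[C@@H](O[Si](C)(C)C(C)(C)C)CC/C(C)=C\[C@@H](O[Si](C(C)C)(C(C)C)C(C)C)[C@@H]43)CC/C(C)=C\[C@@H](O[Si](C(C)C)(C(C)C)C(C)C)[C@H]12 | intermediate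
34 | N-methyl trimethylammonium iodide of 33 | C[N+](C)(C)C[C@H]1C(=O)O[C@H]2/C=C(/C)[C@@H](C[C@H]3C(=O)O[C@H]4/C=C(/C)[C@@H](O[Si](C)(C)C(C)(C)C)CC/C(C)=C\[C@@H](O[Si](C(C)C)(C(C)C)C(C)C)[C@@H]43)CC/C(C)=C\[C@@H](O[Si](C(C)C)(C(C)C)C(C)C)[C@H]12.[I-] | intermediate
35 | 1b-O-tert-butyldimethylsilyl-6a,6b-bis-O-triisopropylsilyl ether of the target (unit a 1R,4Z,6R,7R,8S,9Z; unit b 1S,4Z,6R,7R,8S,9Z,11R) | C=C1C(=O)O[C@H]2/C=C(/C)[C@@H](C[C@H]3C(=O)O[C@H]4/C=C(/C)[C@@H](O[Si](C)(C)C(C)(C)C)CC/C(C)=C\[C@@H](O[Si](C(C)C)(C(C)C)C(C)C)[C@@H]43)CC/C(C)=C\[C@@H](O[Si](C(C)C)(C(C)C)C(C)C)[C@H]12 | intermediate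
36 | CNP0307352.3: (1R,4Z,6R,7S,8S,9Z)-6-hydroxygermacra-4,9,11(13)-trien-12,8-olide (unit a) bonded at C1a to C13b of (1S,4Z,6R,7S,8S,9Z,11R)-1,6-dihydroxygermacra-4,9-dien-12,8-olide (unit b) | C=C1C(=O)O[C@H]2/C=C(/C)[C@@H](C[C@H]3C(=O)O[C@H]4/C=C(/C)[C@@H](O)CC/C(C)=C\[C@@H](O)[C@@H]43)CC/C(C)=C\[C@@H](O)[C@H]12 | target

**Totals**
Total step count: 22.
Longest linear sequence: 14 steps (1, 2, 5, 6, 7, 13, 14, 15, 16, 18, 19, 20, 21, 22; the chains that start from 5 and from 12/13 are equally long).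

**Steps most likely to fail, with fallbacks**

Step 20 (the new nickel coupling). Risks are ionisation of the allylic lactone C8–O bonds instead of the C1a ester, attack at C9a, allyl homocoupling, simple conjugate reduction of 29, and loss of stereospecificity at C1a. The fallback uses known chemistry and sets out from lactone 25 and ester 31. The enolate of 25 (LiN(i-Pr)2, THF, −78 °C) is hydroxymethylated with monomeric formaldehyde anti to the C6 branch to give (1S,4Z,6R,7R,8S,9Z,11S)-1-[(tert-butyldimethylsilyl)oxy]-13-hydroxy-6-[(triisopropylsilyl)oxy]germacra-4,9-dien-12,8-olide F1. I2, PPh3 and imidazole convert it into the corresponding (11R)-13-iodide F2. A nickel-catalysed reductive cross-electrophile coupling of the primary iodide with the allylic ester 31 (NiCl2(dme), 4,4'-di-tert-butyl-2,2'-bipyridine, Zn, MgCl2, pyridine, N,N-dimethylacetamide) then forms the same C1a–C13b bond and comes back to the route at 33, with C11b already fixed trans by the alkylation.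

Step 15 (ten-membered ring by B-alkyl Suzuki coupling). Risks are oligomerisation, protodeboronation and slow closure of a medium ring. The fallback sets out from 23. Hydroboration–oxidation (9-BBN-H; NaBO3·4H2O) gives the primary alcohol (4R,5S)-5-{(1Z,3S)-3-[(tert-butyldimethylsilyl)oxy]-5-hydroxy-2-methylpent-1-en-1-yl}-4-{(1S,2Z)-3-iodo-1-[(triisopropylsilyl)oxy]but-2-en-1-yl}oxolan-2-one F3. I2, PPh3 and imidazole give the corresponding 5-iodopentenyl compound F4. Zinc insertion into the alkyl iodide (Zn dust, LiCl, THF, 40 °C; the vinyl iodide is inert) gives the alkylzinc iodide F5, and an intramolecular Negishi coupling (Pd2(dba)3, SPhos, THF/N-methyl-2-pyrrolidinone, slow addition) comes back to the route at 25.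

Step 19 (Mitsunobu inversion of a hindered macrocyclic allylic alcohol). Risks are elimination, SN2' attack and incomplete inversion. The fallback sets out from 30. Dess–Martin periodinane (NaHCO3, CH2Cl2) gives the enone (4Z,6R,7R,8S,9Z,11S)-13-(dimethylamino)-1-oxo-6-[(triisopropylsilyl)oxy]germacra-4,9-dien-12,8-olide F6. Reagent-controlled reduction with (S)-2-methyl-CBS-oxazaborolidine and catecholborane (toluene, −78 °C; alkenyl as the large group) gives the (1R)-alcohol (1R,4Z,6R,7R,8S,9Z,11S)-13-(dimethylamino)-1-hydroxy-6-[(triisopropylsilyl)oxy]germacra-4,9-dien-12,8-olide F7. Acylation with 3,5-bis(trifluoromethyl)benzoyl chloride and pyridine comes back to the route at 31.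

**Further compounds**
F1 | step 20 | (1S,4Z,6R,7R,8S,9Z,11S)-1-[(tert-butyldimethylsilyl)oxy]-13-hydroxy-6-[(triisopropylsilyl)oxy]germacra-4,9-dien-12,8-olide | OC[C@H]1C(=O)O[C@H]2/C=C(/C)[C@@H](O[Si](C)(C)C(C)(C)C)CC/C(C)=C\[C@@H](O[Si](C(C)C)(C(C)C)C(C)C)[C@@H]21
F2 | step 20 | (1S,4Z,6R,7R,8S,9Z,11R)-1-[(tert-butyldimethylsilyl)oxy]-13-iodo-6-[(triisopropylsilyl)oxy]germacra-4,9-dien-12,8-olide | IC[C@H]1C(=O)O[C@H]2/C=C(/C)[C@@H](O[Si](C)(C)C(C)(C)C)CC/C(C)=C\[C@@H](O[Si](C(C)C)(C(C)C)C(C)C)[C@@H]21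
F3 | step 15 | (4R,5S)-5-{(1Z,3S)-3-[(tert-butyldimethylsilyl)oxy]-5-hydroxy-2-methylpent-1-en-1-yl}-4-{(1S,2Z)-3-iodo-1-[(triisopropylsilyl)oxy]but-2-en-1-yl}oxolan-2-one | O=C1C[C@@H]([C@H](O[Si](C(C)C)(C(C)C)C(C)C)/C=C(/C)I)[C@H](/C=C(/C)[C@@H](O[Si](C)(C)C(C)(C)C)CCO)O1
F4 | step 15 | (4R,5S)-5-{(1Z,3S)-3-[(tert-butyldimethylsilyl)oxy]-5-iodo-2-methylpent-1-en-1-yl}-4-{(1S,2Z)-3-iodo-1-[(triisopropylsilyl)oxy]but-2-en-1-yl}oxolan-2-one | O=C1C[C@@H]([C@H](O[Si](C(C)C)(C(C)C)C(C)C)/C=C(/C)I)[C@H](/C=C(/C)[C@@H](O[Si](C)(C)C(C)(C)C)CCI)O1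
F5 | step 15 | alkylzinc iodide from F4 (zinc on C3) | O=C1C[C@@H]([C@H](O[Si](C(C)C)(C(C)C)C(C)C)/C=C(/C)I)[C@H](/C=C(/C)[C@@H](O[Si](C)(C)C(C)(C)C)CC[Zn]I)O1
F6 | step 19 | (4Z,6R,7R,8S,9Z,11S)-13-(dimethylamino)-1-oxo-6-[(triisopropylsilyl)oxy]germacra-4,9-dien-12,8-olide | CN(C)C[C@H]1C(=O)O[C@H]2/C=C(/C)C(=O)CC/C(C)=C\[C@@H](O[Si](C(C)C)(C(C)C)C(C)C)[C@@H]21
F7 | step 19 | (1R,4Z,6R,7R,8S,9Z,11S)-13-(dimethylamino)-1-hydroxy-6-[(triisopropylsilyl)oxy]germacra-4,9-dien-12,8-olide | CN(C)C[C@H]1C(=O)O[C@H]2/C=C(/C)[C@H](O)CC/C(C)=C\[C@@H](O[Si](C(C)C)(C(C)C)C(C)C)[C@@H]21
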